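## Retrosynthetic overview
1. The spiro centre C5'' is acid-labile, so it is fixed last by equilibration, separation and recycling. The phthalide, the last of the three rings to form, opens to an (R)-o-bromo benzylic alcohol (Br/Li exchange, CO2).
2. The (R)-carbinol C3 comes from asymmetric transfer hydrogenation of an aryl ketone. That ketone comes from 3,5-dimethoxyphenylmagnesium bromide and a spiroketal heptanal (ozonolysis of a terminal alkene).
3. Both spiroketal rings form first, in one operation, by hydrolysis and decarboxylation of an α-acyl-γ-lactone to a γ,γ'-dihydroxy ketone.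
4. Key bond C5''–C9'': crossed Claisen condensation of the lithium enolate of (S)-γ-valerolactone with (S)-γ-(oct-7-enyl)-γ-butyrolactone.
5. Both lactones come from diethyl malonate and an (S)-epoxide: (S)-propylene oxide sets C7'', and 1,2-epoxy-9-decene after hydrolytic kinetic resolution sets C2''.

Assumption: a 1,6-dioxaspiro[4.4]nonane has no useful bias at the spiro carbon (about 1:1 at equilibrium), so C5'' is carried as an epimer mixture and resolved only in the last step.

Locants: phthalide C1–C7a. Spiroketal O1'', C2'' (long chain), C5'' (spiro), O6'', C7'' (CH3), C9'' (CH2 next to C5'' in the methyl-bearing ring). The target is (3R,2''S,5''R,7''S).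

## Route

Step 1
Reactants: 1 (S)-propylene oxide [(2S)-2-methyloxirane]; 2 diethyl malonate
Product: 4 ethyl (5S)-5-methyl-2-oxooxolane-3-carboxylate (C3 epimers), via open-chain hydroxy diester 3 (not isolated)
Conditions: NaOEt (1.05 equiv), EtOH, 0 °C to rt, 16 h; then 1 M HCl
Reagents that add atoms: none
Why: Malonic ester alkylation by epoxide opening, in which the malonate anion attacks the unsubstituted CH2 by SN2, the C–O bond of the stereocentre is never touched (S retained, later C7''), and the alkoxide lactonises onto one ester.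

Step 2
Reactants: 4 ethyl (5S)-5-methyl-2-oxooxolane-3-carboxylate
Product: 7 (S)-γ-valerolactone [(5S)-5-methyloxolan-2-one], via disodium hydroxypropylmalonate 5 (not isolated), via lactone acid 6 (not isolated)
Conditions: NaOH (2.5 equiv), H2O, rt to 50 °C; conc. HCl to pH 1, EtOAc extraction; neat, 140–150 °C until CO2 stops; distil
Reagents that add atoms: none
Why: Saponification, relactonisation on acidification and thermal decarboxylation of the malonic-type acid (end game of the malonic ester synthesis) remove the extra carboxyl group without involving the carbinol stereocentre.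

Step 3
Reactants: 8 rac-2-(oct-7-en-1-yl)oxirane (1,2-epoxy-9-decene)
Product: 9 (2S)-2-(oct-7-en-1-yl)oxirane
Conditions: (S,S)-(salen)Co(OAc) (0.5 mol %, made from (S,S)-(salen)Co, AcOH, air; salen = N,N'-bis(3,5-di-tert-butylsalicylidene)cyclohexane-1,2-diaminate), H2O (0.55 equiv), neat, 0 °C to rt, 16 h; distil
Reagents that add atoms: none
Why: Jacobsen hydrolytic kinetic resolution, in which the (S,S)-catalyst (trivalent cobalt) hydrolyses the (R)-epoxide far faster (selectivity factor above 100 for unbranched terminal epoxides), so unreacted (S)-9 is recovered in about 45% yield and at least 99% ee, which sets the later C2''.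

Step 4
Reactants: 9 (2S)-2-(oct-7-en-1-yl)oxirane; 2 diethyl malonate
Product: 11 ethyl (5S)-5-(oct-7-en-1-yl)-2-oxooxolane-3-carboxylate (C3 epimers), via open-chain hydroxy diester 10 (not isolated)
Conditions: NaOEt (1.1 equiv), EtOH, rt to 60 °C, 6 h; then 1 M HCl
Reagents that add atoms: none
Why: The same malonic ester epoxide opening and lactonisation as in step 1, with SN2 attack at the terminal CH2 leaving the (S)-configured C–O bond intact and the remote alkene inert.

Step 5
Reactants: 11 ethyl (5S)-5-(oct-7-en-1-yl)-2-oxooxolane-3-carboxylate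
Product: 12 (5S)-5-(oct-7-en-1-yl)oxolan-2-one
Conditions: LiCl (2 equiv), H2O (2 equiv), DMSO, 150 °C, 4 h
Reagents that add atoms: none
Why: Krapcho dealkoxycarbonylation removes the ethyl ester under neutral conditions, and the lactone, its carbinol stereocentre and the terminal alkene all survive.

Step 6 (key step)
Reactants: 7 (S)-γ-valerolactone (3.0 equiv); 12 (5S)-5-(oct-7-en-1-yl)oxolan-2-one (1.0 equiv)
Product: 14 (5S)-3-[(4S)-4-hydroxydodec-11-enoyl]-5-methyloxolan-2-one (C3 epimers plus enol/lactol tautomers), via lithium lactone enolate 13 (not isolated)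
Conditions: LDA (3.1 equiv, commercial solution), THF, −78 °C, slow addition of 7, 45 min; then 12, −78 to −30 °C, 3 h; AcOH quench at −78 °C; short silica plug
Reagents that add atoms: none
Why: Crossed Claisen condensation in which the cheap, fully preformed enolate 13 is used in excess both to attack the good acyl acceptor 12 and to deprotonate the β-keto lactone formed (the driving force), while proton exchange or transacylation between the lactones is harmless because the isomeric cross product decarboxylates to the same ketone, and the new α-centre is erased in step 7.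

Step 7
Reactants: 14 (5S)-3-[(4S)-4-hydroxydodec-11-enoyl]-5-methyloxolan-2-one
Product: 17 (2S,7S)-2-methyl-7-(oct-7-en-1-yl)-1,6-dioxaspiro[4.4]nonane (about 1:1 at the spiro carbon), via β-keto acid 15 (not isolated), via dihydroxy ketone 16 (not isolated)
Conditions: H2SO4 (1 M aq.)/1,4-dioxane 1:1, 90 °C, 5 h
Reagents that add atoms: none
Why: Acid hydrolysis of the lactone by acyl–oxygen cleavage (both carbinols stay S) gives a β-keto acid that loses CO2 irreversibly, as in the classical dibutyrolactone to 1,6-dioxaspiro[4.4]nonane sequence, and the γ,γ'-dihydroxy ketone spiroketalises spontaneously to the thermodynamic epimer mixture resolved in step 14.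

Step 8
Reactants: 17 (2S,7S)-2-methyl-7-(oct-7-en-1-yl)-1,6-dioxaspiro[4.4]nonane
Product: 19 7-[(2S,7S)-7-methyl-1,6-dioxaspiro[4.4]nonan-2-yl]heptanal (C5'' epimer mixture), via secondary ozonide 18 (not isolated)
Conditions: O3, CH2Cl2, −78 °C; then Me2S (5 equiv), −78 °C to rt
Reagents that add atoms: ozone, [O-][O+]=O
Why: Ozonolysis with reductive work-up (Criegee mechanism) cleaves the only C=C bond and removes one carbon, so the new aldehyde carbon is the future C3, and the spiroketal has no acetal C–H for ozone to attack.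

Step 9
Reactants: 19 7-[(2S,7S)-7-methyl-1,6-dioxaspiro[4.4]nonan-2-yl]heptanal; 20 1-bromo-3,5-dimethoxybenzene
Product: 22 1-(3,5-dimethoxyphenyl)-7-[(2S,7S)-7-methyl-1,6-dioxaspiro[4.4]nonan-2-yl]heptan-1-ol (both C1 epimers), via 3,5-dimethoxyphenylmagnesium bromide 21 (not isolated)
Conditions: 20 (1.3 equiv), Mg turnings, THF, 40 °C; then 19, THF, −78 to 0 °C; sat. aq. NH4Cl
Reagents that add atoms: none
Why: Grignard addition of an aryl nucleophile to an unhindered aliphatic aldehyde is fast at low temperature, the spiroketal is inert to it, and the uncontrolled carbinol centre is erased in step 10.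

Step 10
Reactants: 22 1-(3,5-dimethoxyphenyl)-7-[(2S,7S)-7-methyl-1,6-dioxaspiro[4.4]nonan-2-yl]heptan-1-ol
Product: 23 1-(3,5-dimethoxyphenyl)-7-[(2S,7S)-7-methyl-1,6-dioxaspiro[4.4]nonan-2-yl]heptan-1-one
Conditions: Dess–Martin periodinane (1.3 equiv), CH2Cl2, 0 °C to rt
Reagents that add atoms: none
Why: Dess–Martin oxidation converts the secondary benzylic alcohol cleanly to the aryl ketone, does not touch the electron-rich arene, and any acetic-acid-induced spiro epimerisation is irrelevant at this stage.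

Step 11
Reactants: 23 1-(3,5-dimethoxyphenyl)-7-[(2S,7S)-7-methyl-1,6-dioxaspiro[4.4]nonan-2-yl]heptan-1-one
Product: 24 (1R)-1-(3,5-dimethoxyphenyl)-7-[(2S,7S)-7-methyl-1,6-dioxaspiro[4.4]nonan-2-yl]heptan-1-ol
Conditions: RuCl[(R,R)-TsDPEN](p-cymene) (1 mol %), HCO2H/Et3N (5:2), 30 °C, 24 h
Reagents that add atoms: none
Why: Noyori–Ikariya asymmetric transfer hydrogenation, in which the CH/π contact between the substrate aryl group and the η6-arene of the (R,R)-catalyst steers hydride delivery, so aryl n-alkyl ketones give the (R)-alcohol (typically 95–98% ee), which sets C3.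

Step 12
Reactants: 24 (1R)-1-(3,5-dimethoxyphenyl)-7-[(2S,7S)-7-methyl-1,6-dioxaspiro[4.4]nonan-2-yl]heptan-1-ol
Product: 25 (1R)-1-(2-bromo-3,5-dimethoxyphenyl)-7-[(2S,7S)-7-methyl-1,6-dioxaspiro[4.4]nonan-2-yl]heptan-1-ol
Conditions: NBS (1.02 equiv), MeCN, 0 °C, dark, 1 h
Reagents that add atoms: N-bromosuccinimide, O=C1CCC(=O)N1Br
Why: Electrophilic aromatic bromination goes to C2 (equivalent to C6), which is para to one OMe and ortho to the other, rather than to the crowded position between the two OMe groups, and it is much faster than oxidation of the carbinol.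

Step 13
Reactants: 25 (1R)-1-(2-bromo-3,5-dimethoxyphenyl)-7-[(2S,7S)-7-methyl-1,6-dioxaspiro[4.4]nonan-2-yl]heptan-1-ol
Product: 28 (3R)-5,7-dimethoxy-3-{6-[(2S,7S)-7-methyl-1,6-dioxaspiro[4.4]nonan-2-yl]hexyl}-2-benzofuran-1(3H)-one (C5'' epimer mixture), via dilithiated aryl alkoxide 26 (not isolated), via hydroxy acid 27 (not isolated)
Conditions: n-BuLi (2.2 equiv), THF, −78 °C, 30 min; dry CO2, −78 to 0 °C; 1 M HCl, rt, 1 h
Reagents that add atoms: carbon dioxide, O=C=O
Why: O–H deprotonation followed by bromine–lithium exchange gives an aryllithium stabilised by the flanking OMe and alkoxide, carboxylation installs C1, and the o-(1-hydroxyalkyl)benzoic acid lactonises on acidification by acyl substitution, so the C3–O bond and the (R) configuration are retained.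

Step 14
Reactants: 28 (3R)-5,7-dimethoxy-3-{6-[(2S,7S)-7-methyl-1,6-dioxaspiro[4.4]nonan-2-yl]hexyl}-2-benzofuran-1(3H)-one (C5'' epimer mixture)
Product: 29 (3R)-5,7-dimethoxy-3-{6-[(2S,5R,7S)-7-methyl-1,6-dioxaspiro[4.4]nonan-2-yl]hexyl}-2-benzofuran-1(3H)-one (target)
Conditions: camphorsulfonic acid (5 mol %), CH2Cl2, rt, 2 h; Et3N; semi-preparative HPLC on silica (hexane/EtOAc); recovered (5''S) epimer resubmitted (2–3 cycles); product kept cold and acid-free
Reagents that add atoms: none
Why: Acid-catalysed spiroketal epimerisation through the ring-opened oxocarbenium ion touches only C5'' and restores the roughly 1:1 equilibrium, normal-phase HPLC delivers the (5''R) isomer (each alkyl group anti to the oxygen of the other ring), and recycling the (5''S) isomer funnels the material into 29.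

## Compound list
1 | (S)-propylene oxide, (2S)-2-methyloxirane | C[C@H]1CO1 | starting material
2 | diethyl malonate | CCOC(=O)CC(=O)OCC | starting material
3 | diethyl 2-[(2S)-2-hydroxypropyl]propanedioate (not isolated) | C[C@H](O)CC(C(=O)OCC)C(=O)OCC | intermediate
4 | ethyl (5S)-5-methyl-2-oxooxolane-3-carboxylate (C3 epimers) | CCOC(=O)C1C[C@H](C)OC1=O | intermediate
5 | disodium 2-[(2S)-2-hydroxypropyl]propanedioate (not isolated) | C[C@H](O)CC(C(=O)[O-])C(=O)[O-].[Na+].[Na+] | intermediate
6 | (5S)-5-methyl-2-oxooxolane-3-carboxylic acid (not isolated) | C[C@H]1CC(C(=O)O)C(=O)O1 | intermediate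
7 | (S)-γ-valerolactone, (5S)-5-methyloxolan-2-one | C[C@H]1CCC(=O)O1 | intermediate
8 | rac-2-(oct-7-en-1-yl)oxirane (1,2-epoxy-9-decene) | C=CCCCCCCC1CO1 | starting material
9 | (2S)-2-(oct-7-en-1-yl)oxirane | C=CCCCCCC[C@H]1CO1 | intermediate
10 | diethyl 2-[(2S)-2-hydroxydec-9-en-1-yl]propanedioate (not isolated) | C=CCCCCCC[C@H](O)CC(C(=O)OCC)C(=O)OCC | intermediate
11 | ethyl (5S)-5-(oct-7-en-1-yl)-2-oxooxolane-3-carboxylate (C3 epimers) | C=CCCCCCC[C@H]1CC(C(=O)OCC)C(=O)O1 | intermediate
12 | (5S)-5-(oct-7-en-1-yl)oxolan-2-one | C=CCCCCCC[C@H]1CCC(=O)O1 | intermediate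
13 | lithium enolate of (S)-γ-valerolactone (not isolated) | C[C@H]1CC=C([O-])O1.[Li+] | intermediate
14 | (5S)-3-[(4S)-4-hydroxydodec-11-enoyl]-5-methyloxolan-2-one (C3 epimers) | C=CCCCCCC[C@H](O)CCC(=O)C1C[C@H](C)OC1=O | intermediate
15 | (6S)-6-hydroxy-2-[(2S)-2-hydroxypropyl]-3-oxotetradec-13-enoic acid (not isolated) | C=CCCCCCC[C@H](O)CCC(=O)C(C[C@H](C)O)C(=O)O | intermediate
16 | (2S,8S)-2,8-dihydroxyhexadec-15-en-5-one (not isolated) | C=CCCCCCC[C@H](O)CCC(=O)CC[C@H](C)O | intermediate
17 | (2S,7S)-2-methyl-7-(oct-7-en-1-yl)-1,6-dioxaspiro[4.4]nonane (spiro epimers) | C=CCCCCCC[C@H]1CCC2(CC[C@H](C)O2)O1 | intermediate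
18 | 3-{6-[(2S,7S)-7-methyl-1,6-dioxaspiro[4.4]nonan-2-yl]hexyl}-1,2,4-trioxolane (not isolated) | C1OOC(CCCCCC[C@H]2CCC3(CC[C@H](C)O3)O2)O1 | intermediate
19 | 7-[(2S,7S)-7-methyl-1,6-dioxaspiro[4.4]nonan-2-yl]heptanal (spiro epimers) | O=CCCCCCC[C@H]1CCC2(CC[C@H](C)O2)O1 | intermediate
20 | 1-bromo-3,5-dimethoxybenzene | COc1cc(Br)cc(OC)c1 | starting material
21 | 3,5-dimethoxyphenylmagnesium bromide (not isolated) | COc1cc([Mg]Br)cc(OC)c1 | intermediate
22 | 1-(3,5-dimethoxyphenyl)-7-[(2S,7S)-7-methyl-1,6-dioxaspiro[4.4]nonan-2-yl]heptan-1-ol (C1 and spiro epimers) | COc1cc(OC)cc(C(O)CCCCCC[C@H]2CCC3(CC[C@H](C)O3)O2)c1 | intermediate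
23 | 1-(3,5-dimethoxyphenyl)-7-[(2S,7S)-7-methyl-1,6-dioxaspiro[4.4]nonan-2-yl]heptan-1-one (spiro epimers) | COc1cc(OC)cc(C(=O)CCCCCC[C@H]2CCC3(CC[C@H](C)O3)O2)c1 | intermediate
24 | (1R)-1-(3,5-dimethoxyphenyl)-7-[(2S,7S)-7-methyl-1,6-dioxaspiro[4.4]nonan-2-yl]heptan-1-ol (spiro epimers) | COc1cc(OC)cc([C@H](O)CCCCCC[C@H]2CCC3(CC[C@H](C)O3)O2)c1 | intermediate
25 | (1R)-1-(2-bromo-3,5-dimethoxyphenyl)-7-[(2S,7S)-7-methyl-1,6-dioxaspiro[4.4]nonan-2-yl]heptan-1-ol (spiro epimers) | COc1cc(OC)c(Br)c([C@H](O)CCCCCC[C@H]2CCC3(CC[C@H](C)O3)O2)c1 | intermediate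
26 | lithium (1R)-1-(2-lithio-3,5-dimethoxyphenyl)-7-[(2S,7S)-7-methyl-1,6-dioxaspiro[4.4]nonan-2-yl]heptan-1-olate (not isolated) | COc1cc(OC)c([Li])c([C@H]([O-])CCCCCC[C@H]2CCC3(CC[C@H](C)O3)O2)c1.[Li+] | intermediate
27 | 2-{(1R)-1-hydroxy-7-[(2S,7S)-7-methyl-1,6-dioxaspiro[4.4]nonan-2-yl]heptyl}-4,6-dimethoxybenzoic acid (not isolated) | COc1cc(OC)c(C(=O)O)c([C@H](O)CCCCCC[C@H]2CCC3(CC[C@H](C)O3)O2)c1 | intermediate
28 | (3R)-5,7-dimethoxy-3-{6-[(2S,7S)-7-methyl-1,6-dioxaspiro[4.4]nonan-2-yl]hexyl}-2-benzofuran-1(3H)-one (spiro epimers) | COc1cc(OC)c2c(c1)[C@@H](CCCCCC[C@H]1CCC3(CC[C@H](C)O3)O1)OC2=O | intermediate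
29 | (3R)-5,7-dimethoxy-3-{6-[(2S,5R,7S)-7-methyl-1,6-dioxaspiro[4.4]nonan-2-yl]hexyl}-2-benzofuran-1(3H)-one | COc1cc(OC)c2c(c1)[C@@H](CCCCCC[C@H]1CC[C@@]3(CC[C@H](C)O3)O1)OC2=O | target

## Step count and risks
Total step count: 14. Longest linear sequence: 12 steps (8 to 29, steps 3–14). The two-step preparation of 7 runs in parallel.

**Step 6, crossed Claisen condensation of two enolisable lactones.** The risks are proton transfer, self-condensation of 12 and low conversion. The fallback sets out from 12 and comes back at 17.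
- Lactone 12 is opened with MeNH(OMe)·HCl and i-PrMgCl (THF, −20 °C) to (4S)-4-hydroxy-N-methoxy-N-methyldodec-11-enamide F1.
- This is silylated at once (TBSCl, imidazole, DMF) to (4S)-4-(tert-butyldimethylsilyloxy)-N-methoxy-N-methyldodec-11-enamide F2.
- This acyl donor carries no free OH, is much less acidic than a lactone, and holds the enolate adduct as a chelate until the quench.
- About 1.5 equiv of enolate 13 (THF, −78 to −40 °C) therefore suffices to give (5S)-3-[(4S)-4-(tert-butyldimethylsilyloxy)dodec-11-enoyl]-5-methyloxolan-2-one F3.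
- Under the aqueous acid of step 7, F3 loses the silyl group to give 14 and runs on through 15 and 16 to 17.

**Step 13, dianion carboxylation.** The risks are protonation or butylation of the hindered aryllithium and incomplete CO2 capture. The fallback sets out from 25 and comes back at 28, and it makes no new isolated compound.
- It is a palladium-catalysed carbonylative lactonisation: Pd(OAc)2 (5 mol %), Xantphos (6 mol %), CO (1 atm), Et3N (3 equiv), toluene, 90 °C.
- Zerovalent palladium inserts into the C–Br bond, CO inserts, and the neighbouring hydroxyl group captures the acyl palladium.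
- Thermal or salt-induced spiro epimerisation does not matter here, because 28 is equilibrated in step 14 anyway.

**Step 14, separation of the C5'' epimers.** The two phthalides differ only at a remote spiro centre, so they may co-elute, and each pass is capped near 50%. The fallback sets out from 25 and comes back at 29. It moves the resolution to the alcohol stage and then closes the phthalide under cold, base-only conditions.
- Mixture 25, whose free OH gives longer retention and a second, independent chance of selectivity on silica, is separated by HPLC.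
- One fraction is (1R)-1-(2-bromo-3,5-dimethoxyphenyl)-7-[(2S,5R,7S)-7-methyl-1,6-dioxaspiro[4.4]nonan-2-yl]heptan-1-ol F4.
- The other is (1R)-1-(2-bromo-3,5-dimethoxyphenyl)-7-[(2S,5S,7S)-7-methyl-1,6-dioxaspiro[4.4]nonan-2-yl]heptan-1-ol F5, which is turned back into 25 with catalytic camphorsulfonic acid and recycled.
- F4 is carbamoylated (NaH, Et2NCOCl, THF, 0 °C to rt) to (1R)-1-(2-bromo-3,5-dimethoxyphenyl)-7-[(2S,5R,7S)-7-methyl-1,6-dioxaspiro[4.4]nonan-2-yl]heptyl N,N-diethylcarbamate F6.
- Treatment with t-BuLi (2.1 equiv, THF, −78 °C) gives the aryllithium (1R)-1-(2-lithio-3,5-dimethoxyphenyl)-7-[(2S,5R,7S)-7-methyl-1,6-dioxaspiro[4.4]nonan-2-yl]heptyl N,N-diethylcarbamate F7.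
- F7 attacks its own carbamate carbonyl (Parham-type cyclisation), expels lithium diethylamide and gives 29 directly after a pH 7 buffer quench. No acid touches the resolved spiro centre.

## Further compounds
F1 | step 6 | (4S)-4-hydroxy-N-methoxy-N-methyldodec-11-enamide | C=CCCCCCC[C@H](O)CCC(=O)N(C)OC
F2 | step 6 | (4S)-4-(tert-butyldimethylsilyloxy)-N-methoxy-N-methyldodec-11-enamide | C=CCCCCCC[C@H](O[Si](C)(C)C(C)(C)C)CCC(=O)N(C)OC
F3 | step 6 | (5S)-3-[(4S)-4-(tert-butyldimethylsilyloxy)dodec-11-enoyl]-5-methyloxolan-2-one | C=CCCCCCC[C@H](O[Si](C)(C)C(C)(C)C)CCC(=O)C1C[C@H](C)OC1=O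
F0 | step 13 | none | none
F4 | step 14 | (1R)-1-(2-bromo-3,5-dimethoxyphenyl)-7-[(2S,5R,7S)-7-methyl-1,6-dioxaspiro[4.4]nonan-2-yl]heptan-1-ol | COc1cc(OC)c(Br)c([C@H](O)CCCCCC[C@H]2CC[C@@]3(CC[C@H](C)O3)O2)c1
F5 | step 14 | (1R)-1-(2-bromo-3,5-dimethoxyphenyl)-7-[(2S,5S,7S)-7-methyl-1,6-dioxaspiro[4.4]nonan-2-yl]heptan-1-ol | COc1cc(OC)c(Br)c([C@H](O)CCCCCC[C@H]2CC[C@]3(CC[C@H](C)O3)O2)c1
F6 | step 14 | (1R)-1-(2-bromo-3,5-dimethoxyphenyl)-7-[(2S,5R,7S)-7-methyl-1,6-dioxaspiro[4.4]nonan-2-yl]heptyl N,N-diethylcarbamate | COc1cc(OC)c(Br)c([C@H](OC(=O)N(CC)CC)CCCCCC[C@H]2CC[C@@]3(CC[C@H](C)O3)O2)c1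
F7 | step 14 | (1R)-1-(2-lithio-3,5-dimethoxyphenyl)-7-[(2S,5R,7S)-7-methyl-1,6-dioxaspiro[4.4]nonan-2-yl]heptyl N,N-diethylcarbamate | COc1cc(OC)c([Li])c([C@H](OC(=O)N(CC)CC)CCCCCC[C@H]2CC[C@@]3(CC[C@H](C)O3)O2)c1
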